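The earlier runs and the new flask were computed for an exercise; noise was put on by code.

The leftover comes first. This flask holds 0.18 M of starting material against 0.171 M of reagent, and in the proposed steps one turnover takes one of each. Reagent is therefore the limiting reagent, and 95.0% is the ceiling on turnovers, the reagent charged over the starting material charged. About 5.00% of the starting material stays over.

all flasks: starting material 0.18 M; reagent 0.171 M; free catalyst 0.18 mM
- beta: scavenger 0.32 M; run made earlier
- flask: scavenger 0.216 M; time 30 min

beta run (percent of the starting material charged)

| time / min | starting material / % | product / % |
|---|---|---|
| 1.50 | 91 | 8 |
| 3.00 | 82 | 19 |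
| 5.00 | 74 | 27 |
| 6.00 | 66 | 31 |
| 8.00 | 59 | 39 |
| 10.0 | 47 | 52 |

(each reading ± 2 percentage points)

- what is said of released group includes idle adduct
- steps that have been proposed: starting material + free catalyst <-> catalyst intermediate A; catalyst intermediate A -> catalyst intermediate B; reagent + catalyst intermediate B -> catalyst intermediate C; catalyst intermediate C <-> released group + catalyst intermediate D; catalyst intermediate D <-> free catalyst + product; reagent + released group <-> idle adduct; scavenger + released group -> scavenged by-product
- the earlier runs do not show how much of reagent is bound; that part of a forecast is a guess
- no earlier run changes the charge of scavenger; that part of a forecast is a guess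

* part of the starting material that has reacted at 30 min
* share of the unused reagent that is free and not bound as idle adduct, at 30 min

Here is the puzzle. The beta run, which has more scavenger and the same other charges, runs nearly straight, with a reading of 52% product at 10.0 min. Carried on to 30 min, that line reads 156% of the charge, more than the ceiling of 95.0%.

Solving each end clears this up. I let the flask follow the line early and sit at the ceiling late. The two meet at 18.3 min, earlier than 30 min, which leaves 11.7 min for a rounded corner as c(reagent) falls. The cut in scavenger from 0.32 M to 0.216 M is a guess on my part: c(scavenger) still exceeds c(reagent) at the charge, so I keep the line. I expect the flask just under the ceiling, and I have no grounds for the free share.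

The forecast says 80% reacted and 55% free, the first lower than my reckoning just under the ceiling, with released group “binding more reagent as idle adduct and slowing the reaction somewhat”.

The flask gives 94.2% reacted, just under the ceiling of 95.0%, and 99.9% free.

    starting material + free catalyst ⇌ catalyst intermediate A (K = 24.0 M⁻¹, k = 18000 M⁻¹ min⁻¹)
    catalyst intermediate A → catalyst intermediate B (k = 810 min⁻¹)
    reagent + catalyst intermediate B → catalyst intermediate C (k = 1700 M⁻¹ min⁻¹)
    catalyst intermediate C ⇌ released group + catalyst intermediate D (K = 0.550 M, k = 110 min⁻¹)
    catalyst intermediate D ⇌ free catalyst + product (K = 4.40 M, k = 310 min⁻¹)
    reagent + released group ⇌ idle adduct, settled at all times (K = 2.10 M⁻¹)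
    scavenger + released group → scavenged by-product (k = 21.0 M⁻¹ min⁻¹)

In the flask at 30.0 min the half-life of reagent by its step with catalyst intermediate B is 2.4 min, short against the flask's 30 min and shorter than the 8.4 min of starting material by the forward rate of its step with free catalyst. At that moment 0.89% of the flask's reagent charge is left, and catalyst intermediate B, the resting state at this time, holds 94.0% of the catalyst. With 0.043 M of reagent in place of 0.171 M, the ceiling becomes 23.9%, and that neighbouring flask holds 23.9% product.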